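**Retrosynthetic overview**
1. Butenolide numbering used throughout: O1, C2 (C=O), C3 (OMe), C4 (catechol aryl), C5 (quaternary). The target comes from its catechol dibenzyl ether 20 by hydrogenolysis.
2. The strategy rests on C5: it carries the ring oxygen O1 and a CH2 bound to C6 of the chroman arene, which is the pattern left when a C2 carboxylate and an aryl group add across a C5=CH2 alkene. Lactone 20 is therefore cut at O1–C5 and at CH2–aryl into diene acid 11 and chroman diazonium salt 19.
3. Acid 11 comes from enol triflate 7 (Claisen acylation of tert-butyl methoxyacetate with the aroyl chloride, then triflation with OTf cis to the ester) by Stille coupling with α-stannylacrylate 9 and tert-butyl ester cleavage.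
4. Salt 19 comes from 4-nitrophenol by propargyl ether formation, Claisen cyclization to the 6-nitrochromene, asymmetric epoxidation, hydrogenation and diazotization.
5. Ring order: the pyran ring of the chroman first (step 8), the butenolide last (step 12); both benzene rings are bought.

Key step: step 12

Remark 1: the sense of induction of a copper/bis(oxazoline) catalyst for this radical class is not established; the (S,S)-ligand is written on the assumption that it gives (S) at C5, and its enantiomer would be used if the opposite sense were found.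
Remark 2: (R,R)-(salen)MnCl is assumed, by analogy with other 2,2-dimethylchromenes, to give the (3R,4R)-epoxide.

**Route**

Step 1
Reactants: 1 3,4-bis(benzyloxy)benzoic acid
Product: 2 3,4-bis(benzyloxy)benzoyl chloride
Conditions: (COCl)2, DMF (cat.), CH2Cl2, 0 °C to rt; concentrate, use crude
Reagents that add atoms: oxalyl chloride, ClC(=O)C(=O)Cl
Why: Acid chloride formation through the catalytic chloroiminium (Vilsmeier-type) species is routine for aryl acids and leaves the benzyl ethers untouched.

Step 2
Reactants: 2 3,4-bis(benzyloxy)benzoyl chloride; 3 tert-butyl methoxyacetate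
Product: 5 tert-butyl 3-[3,4-bis(benzyloxy)phenyl]-2-methoxy-3-oxopropanoate (racemic), via lithium enolate 4 (not isolated)
Conditions: 3 (2.2 equiv), LiN(SiMe3)2 (2.2 equiv), THF, −78 °C; then 2, −78 to 0 °C; aq. NH4Cl
Reagents that add atoms: none
Why: Crossed Claisen condensation (C-acylation of an ester enolate by an aroyl chloride), in which the second equivalent of enolate deprotonates the more acidic β-keto ester and so prevents double acylation.

Step 3
Reactants: 5 tert-butyl 3-[3,4-bis(benzyloxy)phenyl]-2-methoxy-3-oxopropanoate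
Product: 7 tert-butyl (2E)-3-[3,4-bis(benzyloxy)phenyl]-2-methoxy-3-(trifluoromethylsulfonyloxy)prop-2-enoate (OTf cis to the ester), via sodium enolate 6 (not isolated)
Conditions: NaH, CH2Cl2, 0 °C; then Tf2O, −78 to 0 °C
Reagents that add atoms: trifluoromethanesulfonic anhydride, O=S(=O)(OS(=O)(=O)C(F)(F)F)C(F)(F)F
Why: O-Sulfonylation of a β-keto ester enolate; in a non-coordinating solvent the sodium ion bridges the enolate oxygen and the ester carbonyl in a six-membered chelate, so the triflate should form cis to the ester (2E by the sequence rule, because OMe outranks the ester), the geometry to be checked by NOE.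

Step 4
Reactants: 8 methyl propiolate
Product: 9 methyl 2-(tributylstannyl)prop-2-enoate
Conditions: Bu3SnH, Pd(PPh3)4 (2 mol %), THF, 0 °C to rt
Reagents that add atoms: tributyltin hydride, CCCC[SnH](CCCC)CCCC
Why: Palladium-catalysed syn-hydrostannation of an alkynoate, which is known to deliver tin to the α-carbon and hydrogen to the β-carbon.

Step 5
Reactants: 7 enol triflate; 9 methyl 2-(tributylstannyl)prop-2-enoate
Product: 10 1-tert-butyl 5-methyl (2E)-3-[3,4-bis(benzyloxy)phenyl]-2-methoxy-4-methylidenepent-2-enedioate (tert-butyl ester and acrylate unit cis)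
Conditions: Pd(PPh3)4 (10 mol %), CuI (20 mol %), CsF, DMF, 45 °C
Reagents that add atoms: none
Why: Stille coupling of an electron-poor enol triflate, with CuI and fluoride speeding transmetalation of the hindered α-stannylacrylate; oxidative addition and reductive elimination at palladium retain the alkene geometry.

Step 6
Reactants: 10 diene diester
Product: 11 (2E)-3-[3,4-bis(benzyloxy)phenyl]-2-methoxy-4-(methoxycarbonyl)penta-2,4-dienoic acid (acid and acrylate unit cis)
Conditions: CF3CO2H/CH2Cl2 (1:4), 0 °C to rt; toluene azeotrope; use directly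
Reagents that add atoms: none
Why: Acidolysis of the tert-butyl ester by loss of the tert-butyl cation, which under brief anhydrous exposure should spare the methyl ester, the enol ether and the aryl benzyl ethers.

Step 7
Reactants: 12 4-nitrophenol; 13 3-chloro-3-methylbut-1-yne
Product: 14 1-[(2-methylbut-3-yn-2-yl)oxy]-4-nitrobenzene
Conditions: DBU, CuCl2·2H2O (1 mol %), MeCN, 0 °C to rt
Reagents that add atoms: none
Why: Copper-catalysed propargylic substitution through a copper acetylide lets the weakly nucleophilic nitrophenoxide form the tertiary propargyl aryl ether.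

Step 8
Reactants: 14 1-[(2-methylbut-3-yn-2-yl)oxy]-4-nitrobenzene
Product: 15 2,2-dimethyl-6-nitro-2H-chromene
Conditions: 1,2-dichlorobenzene, 180 °C
Reagents that add atoms: none
Why: Aromatic propargyl Claisen rearrangement followed by 1,5-hydrogen shift and oxa-6π electrocyclization closes the pyran ring, the para nitro group leaving two equivalent ortho positions.

Step 9
Reactants: 15 2,2-dimethyl-6-nitro-2H-chromene
Product: 16 (3R,4R)-3,4-epoxy-2,2-dimethyl-6-nitrochroman
Conditions: (R,R)-(salen)MnCl [salen = N,N′-bis(3,5-di-tert-butylsalicylidene)-1,2-cyclohexanediaminate] (3 mol %), 4-phenylpyridine N-oxide, aq. NaOCl (pH 11.3), CH2Cl2, 0 °C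
Reagents that add atoms: sodium hypochlorite, [Na+].[O-]Cl
Why: Jacobsen–Katsuki epoxidation, for which cis-configured 2,2-dimethylchromenes are a favoured substrate class; the chiral salen ligand on the manganese oxo species directs oxygen to one alkene face and sets C3 and C4 (both R).

Step 10
Reactants: 16 (3R,4R)-3,4-epoxy-2,2-dimethyl-6-nitrochroman
Product: 18 (3R)-6-amino-2,2-dimethylchroman-3-ol, via amino epoxide 17 (not isolated)
Conditions: H2 (1 atm), 10% Pd/C, EtOH, rt
Reagents that add atoms: none
Why: Catalytic hydrogenation reduces the nitro group and then cleaves the benzylic C4–O bond of the epoxide by hydrogenolysis; the C3–O bond is not touched, so C3 keeps its R configuration.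

Step 11
Reactants: 18 (3R)-6-amino-2,2-dimethylchroman-3-ol
Product: 19 (3R)-3-hydroxy-2,2-dimethylchroman-6-diazonium tetrafluoroborate
Conditions: t-BuONO, 48% aq. HBF4, EtOH, 0 °C; precipitate with Et2O; use fresh
Reagents that add atoms: tert-butyl nitrite, CC(C)(C)ON=O; tetrafluoroboric acid, [H+].F[B-](F)(F)F
Why: Diazotization of an electron-rich aniline with an alkyl nitrite and HBF4; the alcoholic medium makes any O-nitrosation of the secondary hydroxyl reversible, and a para-alkoxy arenediazonium tetrafluoroborate should be stable enough to isolate.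

Step 12
Reactants: 11 diene acid; 19 chroman diazonium tetrafluoroborate
Product: 20 methyl (2S)-3-[3,4-bis(benzyloxy)phenyl]-2-{[(3R)-3-hydroxy-2,2-dimethylchroman-6-yl]methyl}-4-methoxy-5-oxo-2,5-dihydrofuran-2-carboxylate
Conditions: Cu(MeCN)4PF6 (10 mol %), 2,2′-(propane-2,2-diyl)bis[(4S)-4-tert-butyl-4,5-dihydrooxazole] (12 mol %), 2,6-di-tert-butylpyridine (1.2 equiv), EtOAc, 0 °C to rt, 19 added in portions
Reagents that add atoms: none
Why: Proposed new method: monovalent copper bound to the chiral bis(oxazoline) reduces 19 by single-electron transfer to the chroman-6-yl radical, which adds to the unsubstituted CH2 terminus of the acrylate unit of 11 as in a Meerwein arylation; the tertiary C5 radical, stabilized by its ester and by the C3=C4 bond, is captured by the divalent copper carboxylate of the C2 acid, and C–O reductive elimination from the resulting trivalent copper alkyl closes the lactone and returns monovalent copper. The closest known reaction type is the copper/bis(oxazoline)-catalysed enantioselective radical oxy-arylation (carbolactonization) of alkenoic acids with arenediazonium salts, established for benzylic radicals but not for a radical α to an ester in a cross-conjugated dienoic acid. The butenolide closes by O1–C5 bond formation, 5-exo-trig with respect to the C5=CH2 alkene, after the CH2–aryl bond has formed. The C5 stereocenter is set by the chiral ligand on copper in the C–O bond-forming event; the remote (3R) centre of the chroman is not expected to influence it. The step needs regioselective radical addition, secured by the terminal CH2 against the fully substituted C3=C4 bond, and closure at C5, secured by the cis relation of carboxylate and acrylate unit across C3=C4, which holds O1 over C5.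

Step 13
Reactants: 20 dibenzyl-protected lactone
Product: 21 methyl (2S)-3-(3,4-dihydroxyphenyl)-2-{[(3R)-3-hydroxy-2,2-dimethylchroman-6-yl]methyl}-4-methoxy-5-oxo-2,5-dihydrofuran-2-carboxylate (CNP0289675.1)
Conditions: H2 (1 atm), 10% Pd/C, EtOAc/MeOH, rt
Reagents that add atoms: none
Why: Hydrogenolysis of the two aryl benzyl ethers; the tetrasubstituted C3=C4 bond and the hindered quaternary C5–O1 bond should resist reduction under these mild conditions, so neither stereocenter is touched.

**Compound list**
1 | 3,4-bis(benzyloxy)benzoic acid | OC(=O)c1ccc(OCc2ccccc2)c(OCc2ccccc2)c1 | starting material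
2 | 3,4-bis(benzyloxy)benzoyl chloride | ClC(=O)c1ccc(OCc2ccccc2)c(OCc2ccccc2)c1 | intermediate
3 | tert-butyl methoxyacetate | COCC(=O)OC(C)(C)C | starting material
4 | lithium enolate of tert-butyl methoxyacetate | COC=C([O-])OC(C)(C)C.[Li+] | intermediate
5 | tert-butyl 3-[3,4-bis(benzyloxy)phenyl]-2-methoxy-3-oxopropanoate (racemic) | COC(C(=O)OC(C)(C)C)C(=O)c1ccc(OCc2ccccc2)c(OCc2ccccc2)c1 | intermediate
6 | sodium enolate of 5 (enolate oxygen cis to the ester) | CC(C)(C)OC(=O)/C(OC)=C(/c1ccc(OCc2ccccc2)c(OCc2ccccc2)c1)[O-].[Na+] | intermediate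
7 | tert-butyl (2E)-3-[3,4-bis(benzyloxy)phenyl]-2-methoxy-3-(trifluoromethylsulfonyloxy)prop-2-enoate | CC(C)(C)OC(=O)/C(OC)=C(/c1ccc(OCc2ccccc2)c(OCc2ccccc2)c1)OS(=O)(=O)C(F)(F)F | intermediate
8 | methyl propiolate | C#CC(=O)OC | starting material
9 | methyl 2-(tributylstannyl)prop-2-enoate | CCCC[Sn](CCCC)(CCCC)C(=C)C(=O)OC | intermediate
10 | 1-tert-butyl 5-methyl (2E)-3-[3,4-bis(benzyloxy)phenyl]-2-methoxy-4-methylidenepent-2-enedioate | CC(C)(C)OC(=O)/C(OC)=C(/c1ccc(OCc2ccccc2)c(OCc2ccccc2)c1)C(=C)C(=O)OC | intermediate
11 | (2E)-3-[3,4-bis(benzyloxy)phenyl]-2-methoxy-4-(methoxycarbonyl)penta-2,4-dienoic acid | OC(=O)/C(OC)=C(/c1ccc(OCc2ccccc2)c(OCc2ccccc2)c1)C(=C)C(=O)OC | intermediate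
12 | 4-nitrophenol | Oc1ccc(cc1)[N+](=O)[O-] | starting material
13 | 3-chloro-3-methylbut-1-yne | CC(C)(Cl)C#C | starting material
14 | 1-[(2-methylbut-3-yn-2-yl)oxy]-4-nitrobenzene | CC(C)(Oc1ccc(cc1)[N+](=O)[O-])C#C | intermediate
15 | 2,2-dimethyl-6-nitro-2H-chromene | CC1(C)C=Cc2cc(ccc2O1)[N+](=O)[O-] | intermediate
16 | (3R,4R)-3,4-epoxy-2,2-dimethyl-6-nitrochroman | CC1(C)Oc2ccc(cc2[C@H]3O[C@@H]13)[N+](=O)[O-] | intermediate
17 | (3R,4R)-6-amino-3,4-epoxy-2,2-dimethylchroman | CC1(C)Oc2ccc(N)cc2[C@H]3O[C@@H]13 | intermediate
18 | (3R)-6-amino-2,2-dimethylchroman-3-ol | Nc1ccc2c(c1)C[C@@H](O)C(C)(C)O2 | intermediate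
19 | (3R)-3-hydroxy-2,2-dimethylchroman-6-diazonium tetrafluoroborate | N#[N+]c1ccc2c(c1)C[C@@H](O)C(C)(C)O2.F[B-](F)(F)F | intermediate
20 | methyl (2S)-3-[3,4-bis(benzyloxy)phenyl]-2-{[(3R)-3-hydroxy-2,2-dimethylchroman-6-yl]methyl}-4-methoxy-5-oxo-2,5-dihydrofuran-2-carboxylate | COC(=O)[C@@]1(Cc2ccc3c(c2)C[C@@H](O)C(C)(C)O3)OC(=O)C(OC)=C1c1ccc(OCc2ccccc2)c(OCc2ccccc2)c1 | intermediate
21 | methyl (2S)-3-(3,4-dihydroxyphenyl)-2-{[(3R)-3-hydroxy-2,2-dimethylchroman-6-yl]methyl}-4-methoxy-5-oxo-2,5-dihydrofuran-2-carboxylate | COC(=O)[C@@]1(Cc2ccc3c(c2)C[C@@H](O)C(C)(C)O3)OC(=O)C(OC)=C1c1ccc(O)c(O)c1 | target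

**Step count**
Total: 13 steps. Longest linear sequence: 7 steps (1 → 2 → 5 → 7 → 10 → 11 → 20 → 21, or equally 12 → 14 → 15 → 16 → 18 → 19 → 20 → 21).

**Steps most likely to fail**

Step 12 (proposed new method). The radical may be captured without facial control if C–O bond formation runs through an unbound radical or a cation. The aryl radical may also be quenched by hydrogen abstraction from the benzylic ethers before it adds. Fallback by known chemistry, without control at C5: it sets out from diester 10 and salt 19. A classical Meerwein chloro-arylation (CuCl2, LiCl, acetone/water, rt) should give the tertiary allylic chloride 1-tert-butyl 5-methyl 3-[3,4-bis(benzyloxy)phenyl]-4-chloro-4-{[(3R)-3-hydroxy-2,2-dimethylchroman-6-yl]methyl}-2-methoxypent-2-enedioate F1 as a mixture of C4 epimers. CF3CO2H in CH2Cl2 would free the chloro acid 3-[3,4-bis(benzyloxy)phenyl]-4-chloro-4-{[(3R)-3-hydroxy-2,2-dimethylchroman-6-yl]methyl}-2,5-dimethoxy-5-oxopent-2-enoic acid F2. Ag2CO3 in MeCN would then close the lactone by carboxylate displacement of the ionizable tertiary chloride, giving 20 together with its C5 epimer methyl (2R)-3-[3,4-bis(benzyloxy)phenyl]-2-{[(3R)-3-hydroxy-2,2-dimethylchroman-6-yl]methyl}-4-methoxy-5-oxo-2,5-dihydrofuran-2-carboxylate F3. The chroman carbinol centre makes these two diastereomers, so chromatography (preparative HPLC if needed) should deliver 20, where the route is rejoined.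

Step 5. Transmetalation of the hindered, electron-poor α-stannylacrylate onto a congested tetrasubstituted vinylpalladium may be slow, so that protodestannylation, stannane homocoupling or triflate cleavage take over. Fallback: it sets out from triflate 7. Sonogashira coupling with ethynyltrimethylsilane (Pd(PPh3)2Cl2, CuI, Et3N, THF) should give the silyl enyne tert-butyl 3-[3,4-bis(benzyloxy)phenyl]-2-methoxy-5-(trimethylsilyl)pent-2-en-4-ynoate F4. K2CO3 in MeOH at 0 °C would give the terminal enyne tert-butyl 3-[3,4-bis(benzyloxy)phenyl]-2-methoxypent-2-en-4-ynoate F5. A branched-selective palladium-catalysed methoxycarbonylation (Pd(OAc)2, 2-pyridyldiphenylphosphine, MeSO3H cat., CO, MeOH) would then add H and CO2Me across the alkyne with the ester on the internal carbon, returning to the route at 10.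

Step 3. Geometric control may be lost in the O-sulfonylation if the α-methoxy group offers the metal a competing five-membered chelate, which would place the triflate trans to the ester. Fallback: it sets out from β-keto ester 5. Enol tosylation with TsCl and N-methylimidazole can be steered to either alkene geometry of α-substituted β-keto esters by the base (LiOH for the chelated enolate, Et3N for the open one). Whichever sense this substrate follows, one of the two conditions should give the isomer with ester and sulfonate cis, tert-butyl 3-[3,4-bis(benzyloxy)phenyl]-2-methoxy-3-(tosyloxy)prop-2-enoate F6. Sonogashira coupling of this tosylate with ethynyltrimethylsilane would give the silyl enyne F4 of the preceding fallback, which continues as described there and rejoins the route at 10.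

**Further compounds**
F1 | step 12 | 1-tert-butyl 5-methyl 3-[3,4-bis(benzyloxy)phenyl]-4-chloro-4-{[(3R)-3-hydroxy-2,2-dimethylchroman-6-yl]methyl}-2-methoxypent-2-enedioate (C4 epimers) | CC(C)(C)OC(=O)/C(OC)=C(/c1ccc(OCc2ccccc2)c(OCc2ccccc2)c1)C(Cl)(Cc1ccc2c(c1)C[C@@H](O)C(C)(C)O2)C(=O)OC
F2 | step 12 | 3-[3,4-bis(benzyloxy)phenyl]-4-chloro-4-{[(3R)-3-hydroxy-2,2-dimethylchroman-6-yl]methyl}-2,5-dimethoxy-5-oxopent-2-enoic acid (C4 epimers) | OC(=O)/C(OC)=C(/c1ccc(OCc2ccccc2)c(OCc2ccccc2)c1)C(Cl)(Cc1ccc2c(c1)C[C@@H](O)C(C)(C)O2)C(=O)OC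
F3 | step 12 | methyl (2R)-3-[3,4-bis(benzyloxy)phenyl]-2-{[(3R)-3-hydroxy-2,2-dimethylchroman-6-yl]methyl}-4-methoxy-5-oxo-2,5-dihydrofuran-2-carboxylate | COC(=O)[C@]1(Cc2ccc3c(c2)C[C@@H](O)C(C)(C)O3)OC(=O)C(OC)=C1c1ccc(OCc2ccccc2)c(OCc2ccccc2)c1
F4 | step 5 | tert-butyl 3-[3,4-bis(benzyloxy)phenyl]-2-methoxy-5-(trimethylsilyl)pent-2-en-4-ynoate (ester and alkynyl cis) | CC(C)(C)OC(=O)/C(OC)=C(/c1ccc(OCc2ccccc2)c(OCc2ccccc2)c1)C#C[Si](C)(C)C
F5 | step 5 | tert-butyl 3-[3,4-bis(benzyloxy)phenyl]-2-methoxypent-2-en-4-ynoate (ester and ethynyl cis) | CC(C)(C)OC(=O)/C(OC)=C(/c1ccc(OCc2ccccc2)c(OCc2ccccc2)c1)C#C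
F6 | step 3 | tert-butyl 3-[3,4-bis(benzyloxy)phenyl]-2-methoxy-3-(tosyloxy)prop-2-enoate (ester and OTs cis) | CC(C)(C)OC(=O)/C(OC)=C(/c1ccc(OCc2ccccc2)c(OCc2ccccc2)c1)OS(=O)(=O)c1ccc(C)cc1
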